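**Retrosynthetic overview**
1. The C1 carbinol comes from CBS reduction of a C1 enone, the 4,5-epoxide from peripheral epoxidation, and the lactone (third ring formed) from Pd cyclocarbonylation of a trans 8-hydroxy-7-ethynyl unit.
2. The ten-membered ring (second) comes from anionic oxy-Cope ring expansion of a 1-vinyl-2-isopropenylcyclohexanol (ring C5–C10), with enolate hydroxylation at C1 and Wittig methylenation at C10.
3. The cyclohexanone comes from SmI2 opening of a 7-oxanorbornan-2-one; the isopropenyl group is put on by Pd enolate alkenylation.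
4. The oxa-bridged six-membered carbocycle (first) comes from the key dearomative asymmetric Diels–Alder reaction of 3-methoxyfuran with (E)-4-oxopent-2-enal, which sets C6, C7 and C8; the acetyl group later becomes the C8 oxygen by Baeyer–Villiger oxidation.
5. (E)-4-Oxopent-2-enal comes from oxidative ring opening of 2-methylfuran.

Assumption: atom labels C1–C15 are those of the germacrane skeleton of the target (C6 carries the angelate, C8 the lactone oxygen); the enantiomer of the oxazaborolidinium catalyst that furnishes 5 is the one used.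

**Step 1**
Reactants: 1 2-methylfuran
Product: 3 (E)-4-oxopent-2-enal, via (Z)-4-oxopent-2-enal 2 (not isolated)
Conditions: NBS, NaHCO3, acetone/H2O, −15 °C; then pyridine, rt
Reagents that add atoms: water, O
Why: Oxidative ring opening of a 2-alkylfuran with NBS/water (Achmatowicz-type oxidation) gives the cis 1,4-dicarbonyl, and pyridine isomerises it Z to E; no stereocentre is formed.

**Step 2**
Reactants: 3 (E)-4-oxopent-2-enal; 4 3-methoxyfuran
Product: 5 (1R,2R,3R,4R)-3-acetyl-5-methoxy-7-oxabicyclo[2.2.1]hept-5-ene-2-carbaldehyde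
Conditions: 2-(o-tolyl)-CBS-oxazaborolidine activated with Tf2NH (20 mol%, the catalyst enantiomer that gives 5), CH2Cl2, −78 °C
Reagents that add atoms: none
Why: Proposed new method: dearomative catalytic asymmetric Diels–Alder reaction in which the boron-bound formyl group makes the acetyl-bearing carbon the electrophilic terminus, so it bonds first to the nucleophilic C2 of the furan (CHO carbon ends para to the OMe carbon), CHO goes endo and acetyl exo, and the catalyst face selection fixes C6, C7, C8 and C9 at once; the closest known chemistry is the cationic oxazaborolidine-catalysed Diels–Alder reaction of furan with enals and acrylates.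

**Step 3**
Reactants: 5 oxanorbornene aldehyde
Product: 7 1-(3-endo-ethynyl-6,6-dimethoxy-7-oxabicyclo[2.2.1]hept-2-exo-yl)ethanone, via ethynyl enol ether 6 (not isolated)
Conditions: dimethyl (1-diazo-2-oxopropyl)phosphonate, K2CO3, MeOH, 0 °C to rt; work-up; crude in MeOH, PPTS (cat.), rt
Reagents that add atoms: dimethyl (1-diazo-2-oxopropyl)phosphonate, CC(=O)C(=[N+]=[N-])P(=O)(OC)OC; methanol, CO
Why: Ohira–Bestmann homologation turns the endo aldehyde into the ethynyl group without touching C7, and acid-catalysed addition of methanol to the enol ether masks C10 as a dimethyl ketal.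

**Step 4**
Reactants: 7 ethynyl ketal methyl ketone
Product: 8 3-endo-ethynyl-6,6-dimethoxy-7-oxabicyclo[2.2.1]hept-2-exo-yl acetate
Conditions: mCPBA, NaHCO3, CH2Cl2, rt
Reagents that add atoms: mCPBA, O=C(OO)c1cccc(Cl)c1
Why: Baeyer–Villiger oxidation, in which the secondary C8 migrates in preference to methyl with retention, so the exo acetyl becomes the exo C8–O acetate while the ketal protects the former enol ether.

**Step 5**
Reactants: 8 ethynyl ketal acetate
Product: 10 6-exo-(triisopropylsilyloxy)-5-endo-[(triisopropylsilyl)ethynyl]-7-oxabicyclo[2.2.1]heptan-2-one, via bis-silylated dimethyl ketal 9 (not isolated)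
Conditions: MeLi (3.3 equiv), THF, −78 to 0 °C; TIPSOTf, −78 to 0 °C; then 1 M HCl, THF, rt
Reagents that add atoms: triisopropylsilyl trifluoromethanesulfonate, CC(C)[Si](C(C)C)(C(C)C)OS(=O)(=O)C(F)(F)F; water, O
Why: Methyllithium cleaves the acetate and deprotonates the alkyne, the silyl triflate caps the alkoxide and the acetylide, and acid hydrolysis of the ketal releases the bridged ketone; no stereocentre changes.

**Step 6**
Reactants: 10 bridged ketone
Product: 11 3-endo-(prop-1-en-2-yl)-6-exo-(triisopropylsilyloxy)-5-endo-[(triisopropylsilyl)ethynyl]-7-oxabicyclo[2.2.1]heptan-2-one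
Conditions: Pd2(dba)3 (2.5 mol%), P(t-Bu)3 (6 mol%), LiHMDS (2.2 equiv), 2-bromopropene, THF, 0 °C to rt; NH4Cl at −78 °C
Reagents that add atoms: 2-bromopropene, CC(Br)=C
Why: Pd-catalysed α-alkenylation of a ketone enolate (Buchwald–Hartwig type), where only C5 can enolise because C9 is a bridgehead, and exo-face protonation of the product enolate on quench leaves the isopropenyl group endo (trans to the C6 oxygen).

**Step 7**
Reactants: 11 isopropenyl bridged ketone
Product: 13 all-equatorial 2-(prop-1-en-2-yl)-3-(triethylsilyloxy)-5-(triisopropylsilyloxy)-4-[(triisopropylsilyl)ethynyl]cyclohexan-1-one, via hydroxy ketone 12 (not isolated)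
Conditions: SmI2 (2.2 equiv), THF/MeOH, −78 °C; work-up; crude, TESCl, imidazole, DMF, 0 °C
Reagents that add atoms: chlorotriethylsilane, CC[Si](Cl)(CC)CC
Why: SmI2 reductive cleavage of the α-alkoxy ketone breaks the C9–O bond and releases the C6 hydroxyl, which is silylated in the crude; C5–C8 are untouched.

**Step 8**
Reactants: 13 cyclohexanone
Product: 14 1-ethenyl-2-(prop-1-en-2-yl)-3-(triethylsilyloxy)-5-(triisopropylsilyloxy)-4-[(triisopropylsilyl)ethynyl]cyclohexan-1-ol (vinyl equatorial, trans to isopropenyl)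
Conditions: CeCl3, vinylmagnesium bromide, THF, −78 °C
Reagents that add atoms: vinylmagnesium bromide, C=C[Mg]Br
Why: Organocerium 1,2-addition from the equatorial direction gives the trans-1-vinyl-2-isopropenyl carbinol; either C10 epimer would serve, because C10 becomes sp2 in the next step.

**Step 9**
Reactants: 14 divinyl carbinol
Product: 16 (4E)-1-hydroxy-4-methyl-6-(triethylsilyloxy)-8-(triisopropylsilyloxy)-7-[(triisopropylsilyl)ethynyl]cyclodec-4-en-10-one (target numbering), via potassium enolate 15 (not isolated)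
Conditions: KH, 18-crown-6, THF, 0 °C to rt; then −78 °C, 2-(phenylsulfonyl)-3-phenyloxaziridine; NH4Cl
Reagents that add atoms: 2-(phenylsulfonyl)-3-phenyloxaziridine, O=S(=O)(c1ccccc1)N1OC1c1ccccc1
Why: Anionic oxy-Cope rearrangement through a chair transition state with both ring bonds pseudo-equatorial gives the (E)-cyclodecenone enolate, and its regiodefined C1 is hydroxylated in situ by the Davis oxaziridine (peripheral attack, mainly 1R; this centre is reset in steps 11 and 17).

**Step 10**
Reactants: 16 α-hydroxy ketone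
Product: 17 (4E)-4-methyl-10-methylidene-6-(triethylsilyloxy)-8-(triisopropylsilyloxy)-7-[(triisopropylsilyl)ethynyl]cyclodec-4-en-1-ol
Conditions: Ph3PCH3Br, KOt-Bu, THF, 0 °C to rt
Reagents that add atoms: methyltriphenylphosphonium bromide, C[P+](c1ccccc1)(c1ccccc1)c1ccccc1.[Br-]
Why: Wittig methylenation of the ketone installs the exocyclic C10 methylene (C14).

**Step 11**
Reactants: 17 allylic alcohol
Product: 18 (4E)-4-methyl-10-methylidene-6-(triethylsilyloxy)-8-(triisopropylsilyloxy)-7-[(triisopropylsilyl)ethynyl]cyclodec-4-en-1-one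
Conditions: Dess–Martin periodinane, NaHCO3, CH2Cl2, 0 °C to rt
Reagents that add atoms: none
Why: Dess–Martin oxidation of the only free hydroxyl gives the cross-conjugated enone, which erases C1 and blocks it during the later acylation.

**Step 12**
Reactants: 18 enone
Product: 19 (4E)-6-hydroxy-4-methyl-10-methylidene-8-(triisopropylsilyloxy)-7-[(triisopropylsilyl)ethynyl]cyclodec-4-en-1-one
Conditions: HF·pyridine, pyridine, THF, 0 °C
Reagents that add atoms: none
Why: Selective desilylation: the triethylsilyl ether is cleaved much faster than the two triisopropylsilyl groups, freeing the C6 hydroxyl.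

**Step 13**
Reactants: 19 C6 alcohol
Product: 20 C6 (Z)-2-methylbut-2-enoate (angelate) of 19
Conditions: angelic acid, 2,4,6-trichlorobenzoyl chloride, Et3N, toluene, rt; then 19, 75 °C
Reagents that add atoms: angelic acid, C/C=C(/C)C(=O)O
Why: Yamaguchi-type esterification through the mixed 2,4,6-trichlorobenzoic anhydride acylates the C6 alcohol without Z to E isomerisation of the angelate.

**Step 14**
Reactants: 20 angelate
Product: 21 (4E)-7-ethynyl-8-hydroxy-4-methyl-10-methylidene-1-oxocyclodec-4-en-6-yl (Z)-2-methylbut-2-enoate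
Conditions: TBAF, AcOH, THF, rt
Reagents that add atoms: none
Why: Fluoride cleaves both the triisopropylsilyl ether and the alkynylsilane, revealing the trans homopropargylic alcohol.

**Step 15**
Reactants: 21 hydroxy alkyne
Product: 22 trans-fused 1-oxo-6-angeloyloxy-germacra-4(E),10(14),11(13)-trien-12,8-olide
Conditions: PdCl2 (5 mol%), PPh3 (10 mol%), SnCl2 (5 mol%), CO (7 atm), MeCN, 70 °C
Reagents that add atoms: carbon monoxide, [C-]#[O+]
Why: Norton Pd-catalysed cyclocarbonylation of the 3-butyn-1-ol unit closes the trans-fused α-methylene-γ-butyrolactone (C12 from CO), the ring fusion being fixed by the existing C7 and C8 centres.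

**Step 16**
Reactants: 22 lactone enone
Product: 23 (4R,5R)-4,5-epoxide of 22
Conditions: mCPBA, NaHCO3, CH2Cl2, 0 °C
Reagents that add atoms: mCPBA, O=C(OO)c1cccc(Cl)c1
Why: Prilezhaev epoxidation, in which only the electron-rich trisubstituted 4,5-alkene reacts and attack on the peripheral face of the (E)-cyclodecene (H6 eclipsing the C4 methyl, allylic 1,3-strain) gives the 4R,5R epoxide.

**Step 17**
Reactants: 23 epoxy enone
Product: 24 target CNP0104965.3
Conditions: (R)-2-methyl-CBS-oxazaborolidine, catecholborane, toluene, −78 °C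
Reagents that add atoms: none
Why: Corey–Bakshi–Shibata reduction, a reagent-controlled 1,2-hydride delivery to the enone with the alkenyl group as the large substituent, sets 1S.

**Compound list**
1 | 2-methylfuran | Cc1ccco1 | starting material
2 | (Z)-4-oxopent-2-enal | CC(=O)/C=C\C=O | intermediate
3 | (E)-4-oxopent-2-enal | CC(=O)/C=C/C=O | intermediate
4 | 3-methoxyfuran | COc1ccoc1 | starting material
5 | (1R,2R,3R,4R)-3-acetyl-5-methoxy-7-oxabicyclo[2.2.1]hept-5-ene-2-carbaldehyde (2-endo-CHO, 3-exo-acetyl) | COC1=C[C@H]2O[C@@H]1[C@H](C(C)=O)[C@H]2C=O | intermediate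
6 | 1-(3-endo-ethynyl-6-methoxy-7-oxabicyclo[2.2.1]hept-5-en-2-exo-yl)ethanone (configuration as 5) | COC1=C[C@H]2O[C@@H]1[C@H](C(C)=O)[C@H]2C#C | intermediate
7 | 1-(3-endo-ethynyl-6,6-dimethoxy-7-oxabicyclo[2.2.1]hept-2-exo-yl)ethanone | COC1(OC)C[C@H]2O[C@@H]1[C@H](C(C)=O)[C@H]2C#C | intermediate
8 | 3-endo-ethynyl-6,6-dimethoxy-7-oxabicyclo[2.2.1]hept-2-exo-yl acetate | COC1(OC)C[C@H]2O[C@@H]1[C@H](OC(C)=O)[C@H]2C#C | intermediate
9 | 6,6-dimethoxy-2-exo-(triisopropylsilyloxy)-3-endo-[(triisopropylsilyl)ethynyl]-7-oxabicyclo[2.2.1]heptane | COC1(OC)C[C@H]2O[C@@H]1[C@H](O[Si](C(C)C)(C(C)C)C(C)C)[C@H]2C#C[Si](C(C)C)(C(C)C)C(C)C | intermediate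
10 | 6-exo-(triisopropylsilyloxy)-5-endo-[(triisopropylsilyl)ethynyl]-7-oxabicyclo[2.2.1]heptan-2-one | O=C1C[C@H]2O[C@@H]1[C@H](O[Si](C(C)C)(C(C)C)C(C)C)[C@H]2C#C[Si](C(C)C)(C(C)C)C(C)C | intermediate
11 | 3-endo-(prop-1-en-2-yl) derivative of 10 | O=C1[C@H](C(C)=C)[C@H]2O[C@@H]1[C@H](O[Si](C(C)C)(C(C)C)C(C)C)[C@H]2C#C[Si](C(C)C)(C(C)C)C(C)C | intermediate
12 | all-equatorial (2,3-trans, 3,4-trans, 4,5-trans) 3-hydroxy-2-(prop-1-en-2-yl)-5-(triisopropylsilyloxy)-4-[(triisopropylsilyl)ethynyl]cyclohexan-1-one | O=C1[C@H](C(C)=C)[C@@H](O)[C@H](C#C[Si](C(C)C)(C(C)C)C(C)C)[C@@H](O[Si](C(C)C)(C(C)C)C(C)C)C1 | intermediate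
13 | 3-O-triethylsilyl ether of 12 | O=C1[C@H](C(C)=C)[C@@H](O[Si](CC)(CC)CC)[C@H](C#C[Si](C(C)C)(C(C)C)C(C)C)[C@@H](O[Si](C(C)C)(C(C)C)C(C)C)C1 | intermediate
14 | 1-ethenyl carbinol from 13 (vinyl equatorial and trans to isopropenyl, OH axial) | C=C[C@@]1(O)[C@H](C(C)=C)[C@@H](O[Si](CC)(CC)CC)[C@H](C#C[Si](C(C)C)(C(C)C)C(C)C)[C@@H](O[Si](C(C)C)(C(C)C)C(C)C)C1 | intermediate
15 | potassium C1=C10 enolate of the (4E)-cyclodec-4-en-10-one (6-OTES, 8-OTIPS, 7-silylethynyl) | [K+].[O-]/C1=C\CC/C(C)=C/[C@@H](O[Si](CC)(CC)CC)[C@H](C#C[Si](C(C)C)(C(C)C)C(C)C)[C@@H](O[Si](C(C)C)(C(C)C)C(C)C)C1 | intermediate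
16 | (4E)-1-hydroxy-4-methyl-6-(triethylsilyloxy)-8-(triisopropylsilyloxy)-7-[(triisopropylsilyl)ethynyl]cyclodec-4-en-10-one (target numbering; 1R epimer shown; O6 and O8 α, C7 side chain β) | O=C1C[C@H](O[Si](C(C)C)(C(C)C)C(C)C)[C@@H](C#C[Si](C(C)C)(C(C)C)C(C)C)[C@H](O[Si](CC)(CC)CC)/C=C(\C)CC[C@H]1O | intermediate
17 | 10-methylidene analogue of 16 (C1 alcohol) | C=C1C[C@H](O[Si](C(C)C)(C(C)C)C(C)C)[C@@H](C#C[Si](C(C)C)(C(C)C)C(C)C)[C@H](O[Si](CC)(CC)CC)/C=C(\C)CC[C@H]1O | intermediate
18 | C1 ketone of 17 (10-methylidene enone) | C=C1C[C@H](O[Si](C(C)C)(C(C)C)C(C)C)[C@@H](C#C[Si](C(C)C)(C(C)C)C(C)C)[C@H](O[Si](CC)(CC)CC)/C=C(\C)CCC1=O | intermediate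
19 | C6 alcohol from 18 | C=C1C[C@H](O[Si](C(C)C)(C(C)C)C(C)C)[C@@H](C#C[Si](C(C)C)(C(C)C)C(C)C)[C@H](O)/C=C(\C)CCC1=O | intermediate
20 | C6 angelate of 19 | C=C1C[C@H](O[Si](C(C)C)(C(C)C)C(C)C)[C@@H](C#C[Si](C(C)C)(C(C)C)C(C)C)[C@H](OC(=O)/C(C)=C\C)/C=C(\C)CCC1=O | intermediate
21 | (4E)-7-ethynyl-8-hydroxy-4-methyl-10-methylidene-1-oxocyclodec-4-en-6-yl (Z)-2-methylbut-2-enoate (target numbering) | C=C1C[C@H](O)[C@@H](C#C)[C@H](OC(=O)/C(C)=C\C)/C=C(\C)CCC1=O | intermediate
22 | 1-oxo-6α-angeloyloxy-germacra-4(E),10(14),11(13)-trien-12,8α-olide (trans-fused lactone) | C=C1C(=O)O[C@H]2CC(=C)C(=O)CC/C(C)=C/[C@@H](OC(=O)/C(C)=C\C)[C@H]12 | intermediate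
23 | (4R,5R)-4,5-epoxide of 22 | C=C1C(=O)O[C@H]2CC(=C)C(=O)CC[C@@]3(C)O[C@@H]3[C@@H](OC(=O)/C(C)=C\C)[C@H]12 | intermediate
24 | CNP0104965.3, (1S,4R,5R,6S,7R,8S) | C=C1C(=O)O[C@H]2CC(=C)[C@@H](O)CC[C@@]3(C)O[C@@H]3[C@@H](OC(=O)/C(C)=C\C)[C@H]12 | target

**Totals and risk**
Total step count: 17. Longest linear sequence: 17 steps (1 to 24); 3-methoxyfuran 4 enters at step 2.

Steps most likely to fail:

Step 2 (asymmetric furan Diels–Alder). The Lewis acid may divert the electron-rich furan into Friedel–Crafts or Michael products, or the ee may be low. Fallback, setting out from 3 and 4: the two are combined without catalyst at 12 kbar in CH2Cl2 at rt. The thermal [4+2] gives the racemate, that is 5 together with its mirror image ent-adduct F1, and 5 is obtained by preparative chromatography on a chiral stationary phase. The route is rejoined at 5.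

Step 6 (α-isopropenylation). The Pd-enolate coupling may suffer β-alkoxide elimination or over-alkenylation.

Step 15 (cyclocarbonylation). The allylic angelate or the enone may interfere under the Pd/Sn conditions. Fallback, setting out from 21: Markovnikov hydroiodination of the alkyne with B-iodo-9-BBN then AcOH gives 2-iodoalkene F2, and the lactone is closed by Pd(PPh3)4-catalysed carbonylation (CO 1 atm, Et3N, MeCN, rt). The route is rejoined at 22.

**Further compounds**
F1 | step 2 | (1S,2S,3S,4S)-3-acetyl-5-methoxy-7-oxabicyclo[2.2.1]hept-5-ene-2-carbaldehyde (mirror image of 5) | COC1=C[C@@H]2O[C@H]1[C@@H](C(C)=O)[C@@H]2C=O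
F2 | step 15 | (4E)-8-hydroxy-7-(1-iodoethenyl)-4-methyl-10-methylidene-1-oxocyclodec-4-en-6-yl (Z)-2-methylbut-2-enoate | C=C1C[C@H](O)[C@@H](C(I)=C)[C@H](OC(=O)/C(C)=C\C)/C=C(\C)CCC1=O
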